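**Retrosynthetic overview**
1. The plan rests on C4 of ring C. This carbonyl carbon lies between C4a of ring A, which is electron-rich and flanked by the oxygen-bearing C5 and C8a, and the oxygen-bearing C3. It can therefore be cut free on both sides and supplied as carbon monoxide.
2. Disconnections, backwards: 5-OH from the 5-OMe peri to C4=O, and 3-, 2'- and 4'-OH from benzyl ethers. O1–C2 comes from cyclodehydration of a 2-benzyloxy-1,3-diketone in which only the C8a oxygen carries an acid-labile MOM group. C4a–C4 and C4–C3 are formed together from a ring A iodide, CO and a ring B α-benzyloxy ketone.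
3. Iodide: 3-hydroxy-4,5-dimethoxybenzaldehyde → MOM ether → Baeyer–Villiger → methyl ether → MOM-directed lithiation/iodination. Ketone: 2,4-dihydroxybenzaldehyde → benzylation → Baeyer–Villiger → methylation → bromination → aryllithium plus the Weinreb amide made from benzyloxyacetyl chloride.
4. Ring order: rings A and B come from the starting arenes. Ring C (the pyranone) is the only ring formed, in step 12, after step 11 has laid down its carbon chain.

Key step: step 11

Remark: the target has no stereocentre and no stereodefined double bond, so no step has to set configuration; flavone numbering (O1, C2 to C8a, primed ring B) is used for all intermediates.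

**Step 1**
Reactants: 1 3-hydroxy-4,5-dimethoxybenzaldehyde
Product: 2 3,4-dimethoxy-5-(methoxymethoxy)benzaldehyde
Conditions: MOMCl, K2CO3, acetone, 0 °C → rt
Reagents that add atoms: chloromethyl methyl ether (MOMCl), COCCl
Why: Williamson-type O-alkylation of the only free phenol installs the acid-labile acetal that later directs the lithiation and marks the oxygen destined to become O1.

**Step 2**
Reactants: 2 3,4-dimethoxy-5-(methoxymethoxy)benzaldehyde
Product: 4 3,4-dimethoxy-5-(methoxymethoxy)phenol, via aryl formate 3 (not isolated)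
Conditions: mCPBA, CH2Cl2, 0 °C → rt; aq NaHCO3 wash; then K2CO3 (cat.), MeOH, rt
Reagents that add atoms: 3-chloroperoxybenzoic acid (mCPBA), O=C(OO)c1cccc(Cl)c1
Why: Baeyer–Villiger oxidation of this electron-rich benzaldehyde should proceed with aryl migration (para-methoxy assistance, as with 3,4,5-trimethoxybenzaldehyde), base-catalysed methanolysis then frees the phenol, and the MOM acetal tolerates the weakly acidic peracid.

**Step 3**
Reactants: 4 3,4-dimethoxy-5-(methoxymethoxy)phenol
Product: 5 1,2,5-trimethoxy-3-(methoxymethoxy)benzene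
Conditions: MeI, K2CO3, acetone, reflux
Reagents that add atoms: iodomethane, CI
Why: Williamson ether synthesis on the single free phenol fixes the future C5 oxygen as a base- and organolithium-stable methyl ether.

**Step 4**
Reactants: 5 1,2,5-trimethoxy-3-(methoxymethoxy)benzene
Product: 7 2-iodo-1,4,5-trimethoxy-3-(methoxymethoxy)benzene, via aryllithium 6 (not isolated)
Conditions: n-BuLi (1.2 equiv), Et2O, 0 °C → rt; then I2, THF, −78 °C → rt
Reagents that add atoms: iodine, II
Why: Directed ortho-metalation, in which the chelating OMOM group is a stronger director than OMe, so that of the two doubly flanked ring positions the one between OMOM and OMe should be deprotonated in the weakly coordinating solvent and is then trapped by iodine.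

**Step 5**
Reactants: 8 2,4-dihydroxybenzaldehyde
Product: 9 2,4-bis(benzyloxy)benzaldehyde
Conditions: BnBr (2.4 equiv), K2CO3, DMF, 60 °C
Reagents that add atoms: benzyl bromide, BrCc1ccccc1
Why: Double Williamson benzylation, the warm polar medium also driving alkylation of the hydrogen-bonded 2-OH.

**Step 6**
Reactants: 9 2,4-bis(benzyloxy)benzaldehyde
Product: 11 2,4-bis(benzyloxy)phenol, via aryl formate 10 (not isolated)
Conditions: mCPBA, CH2Cl2, 0 °C → rt; aq NaHCO3 wash; then K2CO3 (cat.), MeOH, rt
Reagents that add atoms: 3-chloroperoxybenzoic acid (mCPBA), O=C(OO)c1cccc(Cl)c1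
Why: Baeyer–Villiger oxidation with aryl migration, favoured by the ortho and para benzyloxy donors, followed by base-catalysed methanolysis of the formate, should give the phenol without touching the benzyl ethers.

**Step 7**
Reactants: 11 2,4-bis(benzyloxy)phenol
Product: 12 2,4-bis(benzyloxy)-1-methoxybenzene
Conditions: MeI, K2CO3, acetone, reflux
Reagents that add atoms: iodomethane, CI
Why: Williamson ether synthesis caps the oxidation-prone phenol at once and sets the future 5'-OMe.

**Step 8**
Reactants: 12 2,4-bis(benzyloxy)-1-methoxybenzene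
Product: 13 1-bromo-2,4-bis(benzyloxy)-5-methoxybenzene
Conditions: NBS (1.0 equiv), MeCN, 0 °C, dark
Reagents that add atoms: N-bromosuccinimide, O=C1CCC(=O)N1Br
Why: Electrophilic aromatic bromination should take the position para to one benzyloxy group and ortho to the other (the site also taken in 1,2,4-trimethoxybenzene), while the polar solvent and darkness suppress radical benzylic bromination.

**Step 9**
Reactants: 14 benzyloxyacetyl chloride
Product: 15 2-(benzyloxy)-N-methoxy-N-methylacetamide
Conditions: MeNH(OMe)·HCl, K2CO3, CH2Cl2–H2O, 0 °C → rt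
Reagents that add atoms: N,O-dimethylhydroxylamine hydrochloride, CNOC.Cl
Why: Schotten–Baumann N-acylation of the hydroxylamine by the acid chloride gives the Weinreb amide.

**Step 10**
Reactants: 13 1-bromo-2,4-bis(benzyloxy)-5-methoxybenzene; 15 2-(benzyloxy)-N-methoxy-N-methylacetamide
Product: 17 2-(benzyloxy)-1-[2,4-bis(benzyloxy)-5-methoxyphenyl]ethanone, via aryllithium 16 (not isolated)
Conditions: n-BuLi (1.05 equiv), THF, −78 °C; then 15, −78 → 0 °C; 1 M HCl aq, 0 °C
Reagents that add atoms: none
Why: Bromine–lithium exchange at −78 °C outruns benzylic deprotonation and the Weinreb ketone synthesis stops at the ketone, a route preferred to a Lewis-acid Friedel–Crafts acylation because the benzyloxyacetyl cation would lose CO and the benzyl ethers would be stripped.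

**Step 11**
Reactants: 7 2-iodo-1,4,5-trimethoxy-3-(methoxymethoxy)benzene; 17 2-(benzyloxy)-1-[2,4-bis(benzyloxy)-5-methoxyphenyl]ethanone; 18 carbon monoxide
Product: 20 2-(benzyloxy)-1-[2,4-bis(benzyloxy)-5-methoxyphenyl]-3-[3,4,6-trimethoxy-2-(methoxymethoxy)phenyl]propane-1,3-dione (central carbon enolisable; configuration undefined), via sodium enolate 19 (not isolated)
Conditions: 17 (2 equiv), NaN(SiMe3)2 (2 equiv), THF, 0 °C; then 7 (1 equiv), Pd(dba)2 (5 mol %), Xantphos (6 mol %), CO (1 atm), 1,4-dioxane, 80 °C; pH 7 buffer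
Reagents that add atoms: none
Why: Zerovalent palladium adds oxidatively to the C–I bond of 7, CO inserts into the crowded aryl–palladium bond, and the aroyl group passes from divalent palladium to the α-carbon of enolate 19 (ligand exchange, then reductive elimination), so that C4a–C4 and C4–C3 form in one operation. The closest known reaction type is the palladium-catalysed carbonylative α-arylation of aryl alkyl ketones with aryl iodides to 1,3-diketones, and the pairing of a di-ortho-oxygenated iodide with an α-alkoxy enolate sits at the demanding end of that scope. No ring is closed, and the only new stereocentre, the central carbon (future C3), is enolisable, is left uncontrolled and becomes sp2 in step 12. The step needs carbonylative C-acylation to win over direct α-arylation and O-acylation: the two ortho oxygens of 7 retard C–C reductive elimination from the arylpalladium enolate but favour CO insertion through relief of strain, the wide bite angle of Xantphos favours reductive elimination from the aroylpalladium enolate, and any enol ester formed is itself an acyl donor towards excess enolate, so that material should drain to the stabilised sodium diketonate. The second equivalent of 19 takes up the acidic proton of 20 and is recovered as 17 on work-up. MOM, benzyl and methyl ethers are inert to the base and the catalyst.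

**Step 12**
Reactants: 20 2-(benzyloxy)-1-[2,4-bis(benzyloxy)-5-methoxyphenyl]-3-[3,4,6-trimethoxy-2-(methoxymethoxy)phenyl]propane-1,3-dione
Product: 22 3-(benzyloxy)-2-[2,4-bis(benzyloxy)-5-methoxyphenyl]-5,7,8-trimethoxy-4H-chromen-4-one, via free phenol diketone 21 (not isolated)
Conditions: conc. HCl aq, i-PrOH–THF, 60 °C
Reagents that add atoms: none
Why: Acid hydrolysis of the MOM acetal frees only the ring A phenol, which adds to the ring B carbonyl (C2) in a six-membered closure and loses water to give the aromatic pyranone (the cyclodehydration that ends a Baker–Venkataraman flavone synthesis), the 2'-oxygen staying blocked as its benzyl ether.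

**Step 13**
Reactants: 22 3-(benzyloxy)-2-[2,4-bis(benzyloxy)-5-methoxyphenyl]-5,7,8-trimethoxy-4H-chromen-4-one
Product: 23 2-(2,4-dihydroxy-5-methoxyphenyl)-3-hydroxy-5,7,8-trimethoxy-4H-chromen-4-one
Conditions: H2 (1 atm), 10% Pd/C, EtOAc–MeOH, rt
Reagents that add atoms: none
Why: Catalytic hydrogenolysis should remove all three benzyl ethers, while the conjugated C2=C3 bond of the flavonol and the aryl methyl ethers persist at atmospheric pressure.

**Step 14**
Reactants: 23 2-(2,4-dihydroxy-5-methoxyphenyl)-3-hydroxy-5,7,8-trimethoxy-4H-chromen-4-one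
Product: 24 2-(2,4-dihydroxy-5-methoxyphenyl)-3,5-dihydroxy-7,8-dimethoxy-4H-chromen-4-one (CNP0319239.0)
Conditions: BCl3 (6 equiv, 1 M in CH2Cl2), CH2Cl2, −40 → 0 °C; then 1 M HCl aq, rt
Reagents that add atoms: none
Why: Chelation-controlled aryl methyl ether cleavage, in which boron held at the C4 carbonyl oxygen activates only the peri 5-OMe for chloride attack on its methyl group, whereas the 7-, 8- and 5'-methoxy groups lack such a neighbour and the low temperature avoids the ring-opening Wessely–Moser isomerisation seen in hot protic acid.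

**Compound list**
1 | 3-hydroxy-4,5-dimethoxybenzaldehyde | COc1cc(C=O)cc(O)c1OC | starting material
2 | 3,4-dimethoxy-5-(methoxymethoxy)benzaldehyde | COCOc1cc(C=O)cc(OC)c1OC | intermediate
3 | 3,4-dimethoxy-5-(methoxymethoxy)phenyl formate | COCOc1cc(OC=O)cc(OC)c1OC | intermediate
4 | 3,4-dimethoxy-5-(methoxymethoxy)phenol | COCOc1cc(O)cc(OC)c1OC | intermediate
5 | 1,2,5-trimethoxy-3-(methoxymethoxy)benzene | COCOc1cc(OC)cc(OC)c1OC | intermediate
6 | [3,4,6-trimethoxy-2-(methoxymethoxy)phenyl]lithium | COCOc1c([Li])c(OC)cc(OC)c1OC | intermediate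
7 | 2-iodo-1,4,5-trimethoxy-3-(methoxymethoxy)benzene | COCOc1c(I)c(OC)cc(OC)c1OC | intermediate
8 | 2,4-dihydroxybenzaldehyde | O=Cc1ccc(O)cc1O | starting material
9 | 2,4-bis(benzyloxy)benzaldehyde | O=Cc1ccc(OCc2ccccc2)cc1OCc1ccccc1 | intermediate
10 | 2,4-bis(benzyloxy)phenyl formate | O=COc1ccc(OCc2ccccc2)cc1OCc1ccccc1 | intermediate
11 | 2,4-bis(benzyloxy)phenol | Oc1ccc(OCc2ccccc2)cc1OCc1ccccc1 | intermediate
12 | 2,4-bis(benzyloxy)-1-methoxybenzene | COc1ccc(OCc2ccccc2)cc1OCc1ccccc1 | intermediate
13 | 1-bromo-2,4-bis(benzyloxy)-5-methoxybenzene | COc1cc(Br)c(OCc2ccccc2)cc1OCc1ccccc1 | intermediate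
14 | benzyloxyacetyl chloride | O=C(Cl)COCc1ccccc1 | starting material
15 | 2-(benzyloxy)-N-methoxy-N-methylacetamide | CON(C)C(=O)COCc1ccccc1 | intermediate
16 | [2,4-bis(benzyloxy)-5-methoxyphenyl]lithium | COc1cc([Li])c(OCc2ccccc2)cc1OCc1ccccc1 | intermediate
17 | 2-(benzyloxy)-1-[2,4-bis(benzyloxy)-5-methoxyphenyl]ethanone | COc1cc(C(=O)COCc2ccccc2)c(OCc2ccccc2)cc1OCc1ccccc1 | intermediate
18 | carbon monoxide | [C-]#[O+] | starting material
19 | sodium enolate of 17 (drawn as the chelated Z form; the geometry has no consequence) | COc1cc(/C([O-])=C/OCc2ccccc2)c(OCc2ccccc2)cc1OCc1ccccc1.[Na+] | intermediate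
20 | 2-(benzyloxy)-1-[2,4-bis(benzyloxy)-5-methoxyphenyl]-3-[3,4,6-trimethoxy-2-(methoxymethoxy)phenyl]propane-1,3-dione (central carbon enolisable, configuration undefined) | COCOc1c(C(=O)C(OCc2ccccc2)C(=O)c2cc(OC)c(OCc3ccccc3)cc2OCc2ccccc2)c(OC)cc(OC)c1OC | intermediate
21 | 2-(benzyloxy)-1-[2,4-bis(benzyloxy)-5-methoxyphenyl]-3-(2-hydroxy-3,4,6-trimethoxyphenyl)propane-1,3-dione (configuration undefined) | COc1cc(OC)c(C(=O)C(OCc2ccccc2)C(=O)c2cc(OC)c(OCc3ccccc3)cc2OCc2ccccc2)c(O)c1OC | intermediate
22 | 3-(benzyloxy)-2-[2,4-bis(benzyloxy)-5-methoxyphenyl]-5,7,8-trimethoxy-4H-chromen-4-one | COc1cc(-c2oc3c(OC)c(OC)cc(OC)c3c(=O)c2OCc2ccccc2)c(OCc2ccccc2)cc1OCc1ccccc1 | intermediate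
23 | 2-(2,4-dihydroxy-5-methoxyphenyl)-3-hydroxy-5,7,8-trimethoxy-4H-chromen-4-one | COc1cc(-c2oc3c(OC)c(OC)cc(OC)c3c(=O)c2O)c(O)cc1O | intermediate
24 | 2-(2,4-dihydroxy-5-methoxyphenyl)-3,5-dihydroxy-7,8-dimethoxy-4H-chromen-4-one (CNP0319239.0) | COc1cc(-c2oc3c(OC)c(OC)cc(O)c3c(=O)c2O)c(O)cc1O | target

**Total step count:** 14
**Longest linear sequence:** 9 steps (5, 6, 7, 8, 10, 11, 12, 13, 14)

**Steps most likely to fail**

Step 11. Capture of the hindered aroylpalladium by the α-alkoxy enolate may be too slow. Hydrodeiodination, attack of the silylamide base on the acyl complex, O-acylation without onward acyl transfer, or loss of the catalyst as palladium black under CO could then take over. The fallback sets out from 5 and 17 and returns at 20; it brings in C4 as a formyl carbon instead of CO. Compound 5 is lithiated as in step 4 (through 6) and quenched with DMF to give 3,4,6-trimethoxy-2-(methoxymethoxy)benzaldehyde F1. Compound 17 is treated with LiN(SiMe3)2 in THF at −78 °C and then with F1 to give the aldol adduct 2-(benzyloxy)-1-[2,4-bis(benzyloxy)-5-methoxyphenyl]-3-hydroxy-3-[3,4,6-trimethoxy-2-(methoxymethoxy)phenyl]propan-1-one F2 as a mixture of diastereomers. Dess–Martin periodinane in CH2Cl2 then oxidises the carbinol to 20.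

Step 4. Site selectivity of the metalation may be poor, with competing deprotonation between the two methoxy groups. The fallback sets out from 5 and returns at 7; it replaces the acetal director by the strongest oxygen-based director, whose only free ortho position is the wanted one.
- The MOM group of 5 is removed (HCl, i-PrOH) to give 2,3,5-trimethoxyphenol F3.
- Diethylcarbamoyl chloride and K2CO3 in MeCN convert it into 2,3,5-trimethoxyphenyl diethylcarbamate F4.
- s-BuLi/TMEDA in THF at −78 °C followed by I2 gives 2-iodo-3,5,6-trimethoxyphenyl diethylcarbamate F5. The temperature is held low to avoid the anionic Fries shift.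
- NaOH in refluxing EtOH cleaves the carbamate to 2-iodo-3,5,6-trimethoxyphenol F6.
- MOMCl/K2CO3 as in step 1 gives 7.

Step 14. Further methyl ethers (the crowded 8-OMe, or the 5'-OMe next to a borate) may be lost. Alternatively the cleavage may stall because boron is tied up at the 3-OH/C4=O site and at the free phenols. The fallback sets out from 4 and returns at 24; it carries the C5 oxygen as a benzyl ether, so that no Lewis-acid demethylation is needed.
- Compound 4 is benzylated (BnBr, K2CO3, DMF) to 1-(benzyloxy)-3,4-dimethoxy-5-(methoxymethoxy)benzene F7.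
- n-BuLi in THF at −78 → −20 °C followed by I2 gives 1-(benzyloxy)-2-iodo-4,5-dimethoxy-3-(methoxymethoxy)benzene F8. At that temperature ring metalation between two oxygen donors should outrun benzylic metalation.
- Coupling with 17 and 18 under the conditions of step 11 gives 2-(benzyloxy)-1-[2,4-bis(benzyloxy)-5-methoxyphenyl]-3-[6-(benzyloxy)-3,4-dimethoxy-2-(methoxymethoxy)phenyl]propane-1,3-dione F9.
- Acid as in step 12 gives 3,5-bis(benzyloxy)-2-[2,4-bis(benzyloxy)-5-methoxyphenyl]-7,8-dimethoxy-4H-chromen-4-one F10.
- Hydrogenolysis as in step 13 removes all four benzyl groups to give 24 directly.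

**Further compounds**
F1 | step 11 | 3,4,6-trimethoxy-2-(methoxymethoxy)benzaldehyde | COCOc1c(C=O)c(OC)cc(OC)c1OC
F2 | step 11 | 2-(benzyloxy)-1-[2,4-bis(benzyloxy)-5-methoxyphenyl]-3-hydroxy-3-[3,4,6-trimethoxy-2-(methoxymethoxy)phenyl]propan-1-one (mixture of diastereomers) | COCOc1c(C(O)C(OCc2ccccc2)C(=O)c2cc(OC)c(OCc3ccccc3)cc2OCc2ccccc2)c(OC)cc(OC)c1OC
F3 | step 4 | 2,3,5-trimethoxyphenol | COc1cc(O)c(OC)c(OC)c1
F4 | step 4 | 2,3,5-trimethoxyphenyl diethylcarbamate | CCN(CC)C(=O)Oc1cc(OC)cc(OC)c1OC
F5 | step 4 | 2-iodo-3,5,6-trimethoxyphenyl diethylcarbamate | CCN(CC)C(=O)Oc1c(I)c(OC)cc(OC)c1OC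
F6 | step 4 | 2-iodo-3,5,6-trimethoxyphenol | COc1cc(OC)c(OC)c(O)c1I
F7 | step 14 | 1-(benzyloxy)-3,4-dimethoxy-5-(methoxymethoxy)benzene | COCOc1cc(OCc2ccccc2)cc(OC)c1OC
F8 | step 14 | 1-(benzyloxy)-2-iodo-4,5-dimethoxy-3-(methoxymethoxy)benzene | COCOc1c(I)c(OCc2ccccc2)cc(OC)c1OC
F9 | step 14 | 2-(benzyloxy)-1-[2,4-bis(benzyloxy)-5-methoxyphenyl]-3-[6-(benzyloxy)-3,4-dimethoxy-2-(methoxymethoxy)phenyl]propane-1,3-dione (configuration undefined) | COCOc1c(C(=O)C(OCc2ccccc2)C(=O)c2cc(OC)c(OCc3ccccc3)cc2OCc2ccccc2)c(OCc2ccccc2)cc(OC)c1OC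
F10 | step 14 | 3,5-bis(benzyloxy)-2-[2,4-bis(benzyloxy)-5-methoxyphenyl]-7,8-dimethoxy-4H-chromen-4-one | COc1cc(-c2oc3c(OC)c(OC)cc(OCc4ccccc4)c3c(=O)c2OCc2ccccc2)c(OCc2ccccc2)cc1OCc1ccccc1
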